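(The rate constants belong to no real substance; the result is computed.)

Each target you make has used one coupling partner and released one by-product, and that by-product can bind a second coupling partner.

    coupling partner + catalyst intermediate A → catalyst intermediate B (k1 = 1.2 × 10⁵ M⁻¹ s⁻¹)
    coupling partner + by-product ⇌ idle adduct, settled at all times (K2 = 2.2 × 10⁵ M⁻¹)
    catalyst intermediate C → catalyst intermediate D (k3 = 45 s⁻¹)
    catalyst intermediate D → free catalyst + target (k4 = 190 s⁻¹)
    catalyst intermediate B → by-product + catalyst intermediate C (k5 = 6100 s⁻¹)
    substrate + free catalyst → catalyst intermediate A (k6 = 1.2 × 10⁷ M⁻¹ s⁻¹)

- ochre: substrate 1.0 mM; coupling partner 1.10 mM; free catalyst 5.0 µM; time 10 s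
- green: substrate 1.0 mM; coupling partner 2.10 mM; free catalyst 5.0 µM; time 10 s

- what is said of by-product includes idle adduct
- run time (ochre): 10 s

- part of the substrate that has reacted at the end, ochre
- part of the substrate that has reacted at the end, green
- what raising the concentration of coupling partner from its lowest to its highest value here does to the part of the substrate that has reacted (changes below 5 percentage points count as none) (it rises / no change / it falls)

Take the binding as balanced. 2.2 × 10⁵ M⁻¹ times the ochre charge of coupling partner gives 240, far above one, so at the start each by-product takes about one more coupling partner out of play. Call 55.0 % the capture point, half the coupling partner charge over the substrate charge: the part of the substrate reacted at which used and bound coupling partner together reach the charge.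

At that point in ochre, free coupling partner equals free by-product, and the balance leaves about 0.0500 mM. Each catalyst then waits 0.167 s per turn, longer than the 0.0222 s catalyst intermediate C takes to become catalyst intermediate D. So you expect ochre to slow sharply and stand a little above 55.0 % at 10 s. Green's capture point is 105 %, above the whole charge. Adding up green's turns, with free coupling partner taken as its charge less twice the substrate reacted, gives 8.07 s for the whole substrate, shorter than 10 s, so you expect green to finish.

The forecast gives 61 % for ochre and 100 % for green, with the trend it rises, saying of ochre past capture: “Turnover then collapses”.

The simulation gives 61.1 % for ochre and 100 % for green; it rises, by 39 percentage points. The forecast held.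

In ochre, at 10.0 s, free coupling partner stood at 1.52 % of its charge and idle adduct at 0.477 mM, while catalyst intermediate A, the resting state, held 94.7 % of the catalyst; the part reacted, past 55.0 %, still crept to 84.4 % by 100 s. In green, substrate reached 0 % by 10.0 s, with 6.3 % of the coupling partner still free. A neighbour of green charged with 4.0 mM of substrate has a capture point of 26.2 %, and at 10.0 s it had reacted 27.0 %.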